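## Analysis of the target

The target is a 2,5-diaryl-3,4-dimethyltetrahydrofuran (ring atoms O1, C2, C3, C4, C5). C2 carries guaiacyl ring B and C5 guaiacyl ring C, and the phenolic oxygen of each ring, para to the ring carbon, is etherified with a 1-(3,4-dimethoxyphenyl)-1-hydroxypropan-2-yl arm (carbinol carbon C7, ether carbon C8; veratryl ring A on the ring B arm, ring D on the ring C arm). It has eight stereocentres and no symmetry: the core is 2S,3S,4S,5R, with ring B, the C4 methyl and ring C on one face and the C3 methyl on the other (2,3-trans, 3,4-trans, 4,5-cis, 2,5-cis). The arm on ring B is 7R,8S (erythro) and the arm on ring C is 7R,8R (threo), so the two phenols must be told apart and each must receive its own arm. The ring ether is doubly benzylic and flanked by electron-rich arenes, so acid can ionise C2 or C5 and hydrogenation can cleave it. The benzylic carbinols are acid-labile too, C8–H is acidic while C7 is a ketone, and all four arenes are easily oxidised. The hard part of the core is the 4,5-cis contact of ring C with the C4 methyl, the more crowded arrangement, which must be made under kinetic control. The plan rests on the chain C5–O1–C2–C3–C4: read from C5 it is a 2-oxahex-5-enyl radical (radical on C5, then O1, C2, C3, and a vinyl group on C3 whose inner carbon is C4 and whose terminal carbon becomes the C4 methyl), so one 5-exo closure forms C4–C5 and the ring.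

## Retrosynthetic reasoning

**Ring C arm.** In 25 the C7–H bond and then the O–C8 bond of the ring C arm are cut: 25 comes from ketone 24 by hydride addition, and 24 from phenol 19 and tosylate 23 by SN2 displacement. The aryl–O–C8 ether is the only link between arm and core, so this cut gives a phenol and an electrophile whose C8 configuration is bought with the chiral pool. The ketone activates C8 for displacement and then serves to set C7. The forward steps must invert C8 without enolisation and deliver hydride without chelation (threo).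

**Ring B arm and phenol differentiation.** The same cut is made at ring B: 19 from 18 by desilylation, 18 from ketone 17 by chelation-controlled reduction (erythro), and 17 from phenol 12 and the enantiomeric tosylate 16. The two phenols are distinguished by a benzyl ether on ring B and a silyl ether on ring C, so 12 comes from 11 by hydrogenolysis. The benzyl group goes first because hydrogenolysis is safest while no benzylic carbinol is present; the silyl ether survives everything in between.

**Arm electrophiles.** 16 and 23 are cut at the carbonyl–aryl bond and at the sulfonate: each comes from its hydroxy ketone (15, 22), which comes from a Weinreb amide (14, 21) of the lactate enantiomers 13 and 20. Both C8 configurations are therefore purchased.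

**Core (key disconnection).** In 11 the C4–C5 bond is cut, giving acid 10. This removes the ring, the C5 stereocentre and the C4 stereocentre in one stroke and leaves an acyclic ether with only two stereocentres (C2, C3). The carboxyl group on C5 is the radical precursor, so its configuration is irrelevant. The forward reaction must close 5-exo, place the new C4 substituent trans to the C3 methyl, place ring C cis to it, and end by hydrogen transfer to the primary radical.

**Ether linkage.** In 10 the O1–C5 bond is cut: acid 10 comes from ester 9, and 9 from alcohol 4 and diazo ester 8 by O–H insertion. This joins the two aryl halves at oxygen under neutral conditions and asks for no stereocontrol at C5.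

**Homoallylic alcohol.** In 4 the C2–C3 bond is cut to aldehyde 1 and crotylboronate 2. A single anti-crotylation sets C2 and C3, the only core stereocentres that are carried through unchanged.

**Diazo ester.** 8 comes from 7 by diazo transfer, 7 from 6 by silylation, and 6 from 5 by esterification.

## Alternatives that were turned down

**Alternative 1:** The two C–CH3 bonds at C3 and C4 are disconnected. In the forward sense Me2CuLi (monovalent copper) adds methyl to the β-carbon of butenolide A2 anti to the γ-aryl group, and the enolate is methylated with MeI anti to the new methyl, giving lactone A1.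
- For: the sense of both additions is substrate-controlled and very well established, and A1 holds the 2,3-trans-3,4-trans array of the target. On predictability of the key step itself this alternative is stronger than a radical closure.
- Against: A1 still lacks ring C. The lactone must be reduced, activated and arylated through a cyclic oxocarbenium ion, and that addition has to put ring C cis to the neighbouring methyl, on the more hindered face. The Lewis acid needed can also ionise the electron-rich benzylic C2. Cuprate-derived enolates alkylate sluggishly, so the tandem step often becomes two, and A2 needs its own asymmetric synthesis.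
- Comparison: the hardest stereocentre, C5, is postponed to a step with weak intrinsic control. The chosen route sets C4 and C5 together under neutral conditions, in a closure whose kinetic preference is the 4,5-cis relation.

**Alternative 2:** The bonds O1–C5 and C2–C3 are disconnected in a [3+2] sense. In the forward sense Sn(OTf)2 (divalent tin) activates the trans donor–acceptor cyclopropane A4; the oxygen of aldehyde A5 attacks the benzylic carbon with inversion and the malonate carbon closes onto the oxocarbenium carbon, giving A3.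
- For: it is the most convergent option. The trans cyclopropane is transferred stereospecifically into the 4,5-cis relation, and 2,5-cis is inherent to the annulation. On convergence and on these two relations it is at least as strong as the chosen route.
- Against: A3 carries a geminal diester at C3. This must be cut down to one methyl group of defined configuration (Krapcho dealkoxycarbonylation, reduction, deoxygenation): three to four steps after the key step, under conditions that endanger the aryl silyl ether. The very electron-rich donor ring lets A4 open to a zwitterion before the aldehyde arrives, which erodes both enantiopurity and the trans-to-cis transfer. Enantiopure A4 is not readily made.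
- Comparison: the chosen route delivers the C4 methyl at the right oxidation level in the ring-forming step, takes its absolute configuration from a robust crotylation, and has no ionisable intermediate at C5.

**Alternative 3:** The O1–C2 bond is disconnected. In the forward sense Ag2O (monovalent silver) oxidises the 4-alkyl-2-methoxyphenol of open-chain carbinol A7 to a para-quinone methide, and the C5 hydroxyl adds to the methide carbon to give A6.
- For: the closure is biomimetic and fast, and A6 emerges with the ring B phenol already free, which saves one deprotection. On end-game economy it is slightly better.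
- Against: all three carbon stereocentres C3, C4 and C5, including the C4/C5 relation, must be built in the acyclic precursor A7, which costs several stereoselective C–C bond formations. The methide can tautomerise to a styrene or dimerise. A6 is itself a 4-alkyl-2-methoxyphenol with a benzylic C2–H, so it can be re-oxidised, with epimerisation at C2 or ring opening. The C2 configuration is not fixed by a defined transition state.
- Comparison: the chosen closure forms a C–C bond and two stereocentres at once from a precursor with two, and both phenols are masked while it happens.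

Key step: step 7

Assumption: the (S)-antipode of the phosphoric acid in step 1 is taken to direct the crotyl group to the Si face of 1; if the sense of induction is the reverse, the (R)-antipode is used and nothing else changes.

## Route

Step 1
Reactants: 1 4-(benzyloxy)-3-methoxybenzaldehyde (O-benzylvanillin); 2 (E)-crotylboronic acid pinacol ester
Product: 4 (1S,2S)-1-[4-(benzyloxy)-3-methoxyphenyl]-2-methylbut-3-en-1-ol, via O-pinacolboryl ether of the homoallylic alcohol 3 (not isolated)
Conditions: (S)-TRIP [(S)-3,3'-bis(2,4,6-triisopropylphenyl)-1,1'-binaphthyl-2,2'-diyl hydrogen phosphate] (5 mol%), 4 Å MS, toluene, −30 °C; aq. NaHCO3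
Reagents that add atoms: none
Why: Chiral phosphoric acid-catalysed crotylboration; the (E)-crotyl geometry passes through a closed six-membered chair transition state to the anti relation of C2–O and C3–methyl, and the acid, hydrogen-bonded to a boronate oxygen and the formyl C–H, exposes the Si face so that C2 is S and C3 is S.

Step 2
Reactants: 5 homovanillic acid
Product: 6 methyl homovanillate
Conditions: MeOH, H2SO4 (cat.), reflux
Reagents that add atoms: methanol, CO
Why: Fischer esterification; the phenol does not react under these conditions.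

Step 3
Reactants: 6 methyl homovanillate
Product: 7 methyl 2-[3-methoxy-4-(triisopropylsilyloxy)phenyl]acetate
Conditions: TIPSCl, imidazole, DMF, rt
Reagents that add atoms: triisopropylsilyl chloride, CC(C)[Si](Cl)(C(C)C)C(C)C
Why: Standard silylation of a phenol; the bulky triisopropylsilyl ether is chosen because it must outlast a saponification and remain orthogonal to the benzyl ether on ring B.

Step 4
Reactants: 7 methyl 2-[3-methoxy-4-(triisopropylsilyloxy)phenyl]acetate
Product: 8 methyl 2-diazo-2-[3-methoxy-4-(triisopropylsilyloxy)phenyl]acetate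
Conditions: p-ABSA, DBU, MeCN, 0 °C to rt
Reagents that add atoms: 4-acetamidobenzenesulfonyl azide (p-ABSA), CC(=O)Nc1ccc(cc1)S(=O)(=O)N=[N+]=[N-]
Why: Regitz diazo transfer to an arylacetate, whose benzylic α-position is acidic enough for DBU; the aryl silyl ether tolerates the amidine base.

Step 5
Reactants: 4 (1S,2S)-1-[4-(benzyloxy)-3-methoxyphenyl]-2-methylbut-3-en-1-ol; 8 methyl 2-diazo-2-[3-methoxy-4-(triisopropylsilyloxy)phenyl]acetate
Product: 9 methyl 2-{[(1S,2S)-1-(4-benzyloxy-3-methoxyphenyl)-2-methylbut-3-en-1-yl]oxy}-2-[3-methoxy-4-(triisopropylsilyloxy)phenyl]acetate (both epimers at the acetate carbon)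
Conditions: Rh2(OAc)4 (1 mol%), CH2Cl2, rt, slow addition of 8 (1.5 equiv)
Reagents that add atoms: none
Why: Rhodium-carbenoid O–H insertion; the hydroxyl oxygen captures the electrophilic aryl(ester)carbenoid (oxonium ylide, proton shift) faster than the unactivated vinyl group is cyclopropanated, C2 and C3 are untouched, and the unselective new carbon is harmless because step 7 destroys it.

Step 6
Reactants: 9 methyl 2-{[(1S,2S)-1-(4-benzyloxy-3-methoxyphenyl)-2-methylbut-3-en-1-yl]oxy}-2-[3-methoxy-4-(triisopropylsilyloxy)phenyl]acetate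
Product: 10 2-{[(1S,2S)-1-(4-benzyloxy-3-methoxyphenyl)-2-methylbut-3-en-1-yl]oxy}-2-[3-methoxy-4-(triisopropylsilyloxy)phenyl]acetic acid (both epimers at the acid-bearing carbon)
Conditions: LiOH·H2O (3 equiv), THF/H2O 3:1, 0 °C to rt; then 1 M HCl to pH 4
Reagents that add atoms: lithium hydroxide, [Li+].[OH-]
Why: Saponification of a methyl ester; the aryl silyl ether, shielded by its isopropyl groups and the ortho methoxy group, should survive hydroxide in the absence of methanol, and epimerisation at the α-carbon does not matter.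

Step 7
Reactants: 10 2-{[(1S,2S)-1-(4-benzyloxy-3-methoxyphenyl)-2-methylbut-3-en-1-yl]oxy}-2-[3-methoxy-4-(triisopropylsilyloxy)phenyl]acetic acid
Product: 11 (2S,3S,4S,5R)-2-[4-(benzyloxy)-3-methoxyphenyl]-5-[3-methoxy-4-(triisopropylsilyloxy)phenyl]-3,4-dimethyltetrahydrofuran
Conditions: 9-mesitylacridine (10 mol%), 2,4,6-triisopropylbenzenethiol (10 mol%), CH2Cl2 (0.02 M, degassed), 400 nm LED, 35 °C
Reagents that add atoms: none
Why: The acridine binds the acid by hydrogen bonding and, on excitation, takes up its proton and electron; loss of CO2 from the carboxyl radical leaves the planar α-alkoxybenzyl radical at C5, so both epimers of 10 converge. This radical adds 5-exo-trig to the inner carbon of the vinyl group (C4–C5 bond, tetrahydrofuran closed), the primary radical takes hydrogen from the thiol to become the C4 methyl, and the thiyl radical is returned to thiol by the acridinyl radical. The closest known reaction type is the 5-exo-trig cyclisation of α-alkoxyalkyl radicals generated by photocatalytic decarboxylation, joined to acridine/thiol hydrodecarboxylation. C4: in the chair-like transition state ring B on C2 and the methyl on C3, fixed trans in step 1, both sit pseudo-equatorial, which turns the alkene so that the new CH2 ends up trans to the C3 methyl and cis to ring B. C5: ring C on the radical carbon takes the outward pseudo-equatorial position of the same chair, which puts it cis to the new C4 substituent and therefore cis to ring B. The step needs 5-exo over 6-endo closure and cyclisation before reduction: the first is the kinetic preference of hexenyl-type radicals, and the second is secured by a hindered arenethiol in small amount, which transfers hydrogen slowly to the congested, stabilised benzylic radical but at once to the primary radical, so that closure cannot reverse.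

Step 8
Reactants: 11 (2S,3S,4S,5R)-2-[4-(benzyloxy)-3-methoxyphenyl]-5-[3-methoxy-4-(triisopropylsilyloxy)phenyl]-3,4-dimethyltetrahydrofuran
Product: 12 2-methoxy-4-{(2S,3S,4S,5R)-5-[3-methoxy-4-(triisopropylsilyloxy)phenyl]-3,4-dimethyltetrahydrofuran-2-yl}phenol
Conditions: H2 (1 atm), Pd/C (10%), EtOAc, rt, stopped after one equivalent of H2
Reagents that add atoms: none
Why: Hydrogenolysis of a benzyl aryl ether, which is far faster than cleavage of the hindered secondary ring C–O bonds under neutral conditions; the silyl ether is inert and no benzylic carbinol is present yet.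

Step 9
Reactants: 13 methyl (R)-lactate
Product: 14 (R)-2-hydroxy-N-methoxy-N-methylpropanamide
Conditions: MeNH(OMe)·HCl, iPrMgCl, THF, −20 to 0 °C; aq. NH4Cl
Reagents that add atoms: N,O-dimethylhydroxylamine hydrochloride, CNOC.Cl
Why: Aminolysis of the ester by the magnesium amide formed in the flask gives the Weinreb amide; the α-carbon is protected from enolisation as the magnesium alkoxide, so the R configuration is kept.

Step 10
Reactants: 14 (R)-2-hydroxy-N-methoxy-N-methylpropanamide
Product: 15 (R)-1-(3,4-dimethoxyphenyl)-2-hydroxypropan-1-one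
Conditions: 3,4-(MeO)2C6H3MgBr (2.5 equiv), THF, 0 °C; aq. NH4Cl
Reagents that add atoms: 3,4-dimethoxyphenylmagnesium bromide, COc1ccc([Mg]Br)cc1OC
Why: Grignard addition to a Weinreb amide; the chelated tetrahedral intermediate holds until work-up, so neither over-addition nor enolisation of the ketone occurs, and the first equivalent only deprotonates the hydroxyl group.

Step 11
Reactants: 15 (R)-1-(3,4-dimethoxyphenyl)-2-hydroxypropan-1-one
Product: 16 (R)-1-(3,4-dimethoxyphenyl)-1-oxopropan-2-yl 4-methylbenzenesulfonate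
Conditions: TsCl, Et3N, DMAP (cat.), CH2Cl2, 0 °C
Reagents that add atoms: 4-toluenesulfonyl chloride, Cc1ccc(cc1)S(Cl)(=O)=O
Why: Sulfonylation at oxygen leaves the C8 configuration untouched and turns C8 into a carbonyl-activated SN2 electrophile.

Step 12
Reactants: 12 2-methoxy-4-{(2S,3S,4S,5R)-5-[3-methoxy-4-(triisopropylsilyloxy)phenyl]-3,4-dimethyltetrahydrofuran-2-yl}phenol; 16 (R)-1-(3,4-dimethoxyphenyl)-1-oxopropan-2-yl 4-methylbenzenesulfonate
Product: 17 (S)-1-(3,4-dimethoxyphenyl)-2-(2-methoxy-4-{(2S,3S,4S,5R)-5-[3-methoxy-4-(triisopropylsilyloxy)phenyl]-3,4-dimethyltetrahydrofuran-2-yl}phenoxy)propan-1-one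
Conditions: BEMP (1.2 equiv), CH2Cl2, 0 °C to rt
Reagents that add atoms: none
Why: SN2 displacement of an α-keto tosylate by a phenoxide with inversion (8R to 8S); the neighbouring carbonyl makes the displacement fast at low temperature, and a phosphazene base buffered by the phenol keeps enolisation of tosylate and product slow.

Step 13
Reactants: 17 (S)-1-(3,4-dimethoxyphenyl)-2-(2-methoxy-4-{(2S,3S,4S,5R)-5-[3-methoxy-4-(triisopropylsilyloxy)phenyl]-3,4-dimethyltetrahydrofuran-2-yl}phenoxy)propan-1-one
Product: 18 (1R,2S)-1-(3,4-dimethoxyphenyl)-2-(2-methoxy-4-{(2S,3S,4S,5R)-5-[3-methoxy-4-(triisopropylsilyloxy)phenyl]-3,4-dimethyltetrahydrofuran-2-yl}phenoxy)propan-1-ol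
Conditions: Zn(BH4)2, Et2O, −20 to 0 °C; aq. NH4Cl
Reagents that add atoms: none
Why: Chelation-controlled ketone reduction; zinc bridges the carbonyl oxygen and the aryloxy oxygen (with the ortho methoxy group as a further donor), hydride enters past C8–H and not past the C8 methyl, and the 8S ketone gives the 7R carbinol, the erythro arm.

Step 14
Reactants: 18 (1R,2S)-1-(3,4-dimethoxyphenyl)-2-(2-methoxy-4-{(2S,3S,4S,5R)-5-[3-methoxy-4-(triisopropylsilyloxy)phenyl]-3,4-dimethyltetrahydrofuran-2-yl}phenoxy)propan-1-ol
Product: 19 (1R,2S)-1-(3,4-dimethoxyphenyl)-2-{4-[(2S,3S,4S,5R)-5-(4-hydroxy-3-methoxyphenyl)-3,4-dimethyltetrahydrofuran-2-yl]-2-methoxyphenoxy}propan-1-ol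
Conditions: TBAF, THF, 0 °C; aq. NH4Cl
Reagents that add atoms: none
Why: Fluoride cleaves the aryl silyl ether selectively; alkyl aryl ethers, the carbinol and the ring are inert.

Step 15
Reactants: 20 ethyl (S)-lactate
Product: 21 (S)-2-hydroxy-N-methoxy-N-methylpropanamide
Conditions: MeNH(OMe)·HCl, iPrMgCl, THF, −20 to 0 °C; aq. NH4Cl
Reagents that add atoms: N,O-dimethylhydroxylamine hydrochloride, CNOC.Cl
Why: Same Weinreb amide formation as step 9, in the enantiomeric series.

Step 16
Reactants: 21 (S)-2-hydroxy-N-methoxy-N-methylpropanamide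
Product: 22 (S)-1-(3,4-dimethoxyphenyl)-2-hydroxypropan-1-one
Conditions: 3,4-(MeO)2C6H3MgBr (2.5 equiv), THF, 0 °C; aq. NH4Cl
Reagents that add atoms: 3,4-dimethoxyphenylmagnesium bromide, COc1ccc([Mg]Br)cc1OC
Why: Same Grignard addition to a Weinreb amide as step 10.

Step 17
Reactants: 22 (S)-1-(3,4-dimethoxyphenyl)-2-hydroxypropan-1-one
Product: 23 (S)-1-(3,4-dimethoxyphenyl)-1-oxopropan-2-yl 4-methylbenzenesulfonate
Conditions: TsCl, Et3N, DMAP (cat.), CH2Cl2, 0 °C
Reagents that add atoms: 4-toluenesulfonyl chloride, Cc1ccc(cc1)S(Cl)(=O)=O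
Why: Same O-sulfonylation as step 11.

Step 18
Reactants: 19 (1R,2S)-1-(3,4-dimethoxyphenyl)-2-{4-[(2S,3S,4S,5R)-5-(4-hydroxy-3-methoxyphenyl)-3,4-dimethyltetrahydrofuran-2-yl]-2-methoxyphenoxy}propan-1-ol; 23 (S)-1-(3,4-dimethoxyphenyl)-1-oxopropan-2-yl 4-methylbenzenesulfonate
Product: 24 (R)-1-(3,4-dimethoxyphenyl)-2-{4-[(2R,3S,4S,5S)-5-(4-{[(1R,2S)-1-(3,4-dimethoxyphenyl)-1-hydroxypropan-2-yl]oxy}-3-methoxyphenyl)-3,4-dimethyltetrahydrofuran-2-yl]-2-methoxyphenoxy}propan-1-one
Conditions: BEMP (1.2 equiv), CH2Cl2, 0 °C to rt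
Reagents that add atoms: none
Why: SN2 displacement with inversion as in step 12 (8S tosylate to 8R ether); only the phenol is acidic enough to be deprotonated, so the free carbinol of the first arm does not compete.

Step 19
Reactants: 24 (R)-1-(3,4-dimethoxyphenyl)-2-{4-[(2R,3S,4S,5S)-5-(4-{[(1R,2S)-1-(3,4-dimethoxyphenyl)-1-hydroxypropan-2-yl]oxy}-3-methoxyphenyl)-3,4-dimethyltetrahydrofuran-2-yl]-2-methoxyphenoxy}propan-1-one
Product: 25 (1R,2S)-1-(3,4-dimethoxyphenyl)-2-{4-[(2S,3S,4S,5R)-5-(4-{[(1R,2R)-1-(3,4-dimethoxyphenyl)-1-hydroxypropan-2-yl]oxy}-3-methoxyphenyl)-3,4-dimethyltetrahydrofuran-2-yl]-2-methoxyphenoxy}propan-1-ol (target, CNP0116650.9)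
Conditions: polymer-supported borohydride (quaternary ammonium resin, BH4− form), MeOH/CH2Cl2, 0 °C to rt
Reagents that add atoms: none
Why: Ketone reduction without a chelating cation; in the polar Felkin–Anh arrangement the C8–OAr bond lies anti to the incoming hydride, which passes C8–H, and the 8R ketone gives the 7R carbinol, the threo arm; no other group in 24 is reducible.

## Compound list

1 | 4-(benzyloxy)-3-methoxybenzaldehyde (O-benzylvanillin) | COc1cc(C=O)ccc1OCc1ccccc1 | starting material
2 | (E)-crotylboronic acid pinacol ester | C/C=C/CB1OC(C)(C)C(C)(C)O1 | starting material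
3 | 2-{[(1S,2S)-1-(4-benzyloxy-3-methoxyphenyl)-2-methylbut-3-en-1-yl]oxy}-4,4,5,5-tetramethyl-1,3,2-dioxaborolane | COc1cc(ccc1OCc1ccccc1)[C@@H](OB1OC(C)(C)C(C)(C)O1)[C@@H](C)C=C | intermediate
4 | (1S,2S)-1-[4-(benzyloxy)-3-methoxyphenyl]-2-methylbut-3-en-1-ol | COc1cc(ccc1OCc1ccccc1)[C@@H](O)[C@@H](C)C=C | intermediate
5 | homovanillic acid | COc1cc(CC(=O)O)ccc1O | starting material
6 | methyl homovanillate | COC(=O)Cc1ccc(O)c(OC)c1 | intermediate
7 | methyl 2-[3-methoxy-4-(triisopropylsilyloxy)phenyl]acetate | COC(=O)Cc1ccc(O[Si](C(C)C)(C(C)C)C(C)C)c(OC)c1 | intermediate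
8 | methyl 2-diazo-2-[3-methoxy-4-(triisopropylsilyloxy)phenyl]acetate | COC(=O)C(=[N+]=[N-])c1ccc(O[Si](C(C)C)(C(C)C)C(C)C)c(OC)c1 | intermediate
9 | methyl 2-{[(1S,2S)-1-(4-benzyloxy-3-methoxyphenyl)-2-methylbut-3-en-1-yl]oxy}-2-[3-methoxy-4-(triisopropylsilyloxy)phenyl]acetate, both epimers at the acetate carbon | COc1cc(ccc1OCc1ccccc1)[C@@H](OC(C(=O)OC)c1ccc(O[Si](C(C)C)(C(C)C)C(C)C)c(OC)c1)[C@@H](C)C=C | intermediate
10 | 2-{[(1S,2S)-1-(4-benzyloxy-3-methoxyphenyl)-2-methylbut-3-en-1-yl]oxy}-2-[3-methoxy-4-(triisopropylsilyloxy)phenyl]acetic acid, both epimers at the acid-bearing carbon | COc1cc(ccc1OCc1ccccc1)[C@@H](OC(C(=O)O)c1ccc(O[Si](C(C)C)(C(C)C)C(C)C)c(OC)c1)[C@@H](C)C=C | intermediate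
11 | (2S,3S,4S,5R)-2-[4-(benzyloxy)-3-methoxyphenyl]-5-[3-methoxy-4-(triisopropylsilyloxy)phenyl]-3,4-dimethyltetrahydrofuran | COc1cc(ccc1OCc1ccccc1)[C@H]1O[C@@H](c2ccc(O[Si](C(C)C)(C(C)C)C(C)C)c(OC)c2)[C@@H](C)[C@@H]1C | intermediate
12 | 2-methoxy-4-{(2S,3S,4S,5R)-5-[3-methoxy-4-(triisopropylsilyloxy)phenyl]-3,4-dimethyltetrahydrofuran-2-yl}phenol | COc1cc(ccc1O)[C@H]1O[C@@H](c2ccc(O[Si](C(C)C)(C(C)C)C(C)C)c(OC)c2)[C@@H](C)[C@@H]1C | intermediate
13 | methyl (R)-lactate | C[C@@H](O)C(=O)OC | starting material
14 | (R)-2-hydroxy-N-methoxy-N-methylpropanamide | C[C@@H](O)C(=O)N(C)OC | intermediate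
15 | (R)-1-(3,4-dimethoxyphenyl)-2-hydroxypropan-1-one | C[C@@H](O)C(=O)c1ccc(OC)c(OC)c1 | intermediate
16 | (R)-1-(3,4-dimethoxyphenyl)-1-oxopropan-2-yl 4-methylbenzenesulfonate | C[C@@H](OS(=O)(=O)c1ccc(C)cc1)C(=O)c1ccc(OC)c(OC)c1 | intermediate
17 | (S)-1-(3,4-dimethoxyphenyl)-2-(2-methoxy-4-{(2S,3S,4S,5R)-5-[3-methoxy-4-(triisopropylsilyloxy)phenyl]-3,4-dimethyltetrahydrofuran-2-yl}phenoxy)propan-1-one | COc1ccc(C(=O)[C@H](C)Oc2ccc([C@H]3O[C@@H](c4ccc(O[Si](C(C)C)(C(C)C)C(C)C)c(OC)c4)[C@@H](C)[C@@H]3C)cc2OC)cc1OC | intermediate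
18 | (1R,2S)-1-(3,4-dimethoxyphenyl)-2-(2-methoxy-4-{(2S,3S,4S,5R)-5-[3-methoxy-4-(triisopropylsilyloxy)phenyl]-3,4-dimethyltetrahydrofuran-2-yl}phenoxy)propan-1-ol | COc1ccc([C@@H](O)[C@H](C)Oc2ccc([C@H]3O[C@@H](c4ccc(O[Si](C(C)C)(C(C)C)C(C)C)c(OC)c4)[C@@H](C)[C@@H]3C)cc2OC)cc1OC | intermediate
19 | (1R,2S)-1-(3,4-dimethoxyphenyl)-2-{4-[(2S,3S,4S,5R)-5-(4-hydroxy-3-methoxyphenyl)-3,4-dimethyltetrahydrofuran-2-yl]-2-methoxyphenoxy}propan-1-ol | COc1ccc([C@@H](O)[C@H](C)Oc2ccc([C@H]3O[C@@H](c4ccc(O)c(OC)c4)[C@@H](C)[C@@H]3C)cc2OC)cc1OC | intermediate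
20 | ethyl (S)-lactate | C[C@H](O)C(=O)OCC | starting material
21 | (S)-2-hydroxy-N-methoxy-N-methylpropanamide | C[C@H](O)C(=O)N(C)OC | intermediate
22 | (S)-1-(3,4-dimethoxyphenyl)-2-hydroxypropan-1-one | C[C@H](O)C(=O)c1ccc(OC)c(OC)c1 | intermediate
23 | (S)-1-(3,4-dimethoxyphenyl)-1-oxopropan-2-yl 4-methylbenzenesulfonate | C[C@H](OS(=O)(=O)c1ccc(C)cc1)C(=O)c1ccc(OC)c(OC)c1 | intermediate
24 | (R)-1-(3,4-dimethoxyphenyl)-2-{4-[(2R,3S,4S,5S)-5-(4-{[(1R,2S)-1-(3,4-dimethoxyphenyl)-1-hydroxypropan-2-yl]oxy}-3-methoxyphenyl)-3,4-dimethyltetrahydrofuran-2-yl]-2-methoxyphenoxy}propan-1-one | COc1ccc([C@@H](O)[C@H](C)Oc2ccc([C@H]3O[C@@H](c4ccc(O[C@H](C)C(=O)c5ccc(OC)c(OC)c5)c(OC)c4)[C@@H](C)[C@@H]3C)cc2OC)cc1OC | intermediate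
25 | (1R,2S)-1-(3,4-dimethoxyphenyl)-2-{4-[(2S,3S,4S,5R)-5-(4-{[(1R,2R)-1-(3,4-dimethoxyphenyl)-1-hydroxypropan-2-yl]oxy}-3-methoxyphenyl)-3,4-dimethyltetrahydrofuran-2-yl]-2-methoxyphenoxy}propan-1-ol | COc1ccc([C@@H](O)[C@H](C)Oc2ccc([C@H]3O[C@@H](c4ccc(O[C@H](C)[C@H](O)c5ccc(OC)c(OC)c5)c(OC)c4)[C@@H](C)[C@@H]3C)cc2OC)cc1OC | target

## Step count and least certain steps

Total step count: 19. Longest linear sequence: 12 steps (steps 2 to 8, 12 to 14, 18 and 19, from homovanillic acid 5).

**Step 7 (key step).** The stabilised, planar C5 radical may close too slowly. Hydrogen transfer from the thiol, coupling with the acridinyl radical, or cleavage of the O1–C2 bond would then overtake ring closure. A second concern is incomplete cis selectivity at C5, because closure of a benzylic radical has a late transition state and could reverse before the primary radical is quenched. The fallback makes the acceptor electron-poor, so that closure becomes polarity-matched, fast and irreversible. It sets out from acid 10: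
- Cross-metathesis of 10 with phenyl vinyl sulfone (second-generation Grubbs catalyst, RuCl2(=CHPh)(PCy3)(H2IMes), CH2Cl2, 40 °C) should give 2-{[(1S,2S,3E)-1-(4-benzyloxy-3-methoxyphenyl)-2-methyl-4-(phenylsulfonyl)but-3-en-1-yl]oxy}-2-[3-methoxy-4-(triisopropylsilyloxy)phenyl]acetic acid F1.
- The same acridine photocatalysis without thiol should then close the ring by Giese-type 5-exo addition to the β-carbon of the vinyl sulfone. The α-sulfonyl radical is reduced by the acridinyl radical, giving (2S,3S,4S,5R)-2-(4-benzyloxy-3-methoxyphenyl)-5-[3-methoxy-4-(triisopropylsilyloxy)phenyl]-3-methyl-4-[(phenylsulfonyl)methyl]tetrahydrofuran F2.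
- Reductive desulfonylation (Na(Hg), Na2HPO4, MeOH/THF, −20 °C) converts the sulfonylmethyl group into the C4 methyl and comes back to the route at 11.

**Step 5.** Cyclopropanation of the vinyl group or dimerisation of the carbenoid may outrun O–H insertion at the hindered secondary hydroxyl. The fallback forms the same ether by ionic substitution. It sets out from 7: enolate bromination (LiN(SiMe3)2, Me3SiCl, THF, −78 °C; then NBS) should give methyl 2-bromo-2-[3-methoxy-4-(triisopropylsilyloxy)phenyl]acetate F3. Silver-assisted etherification of alcohol 4 with F3 (AgOTf, 2,6-di-tert-butyl-4-methylpyridine, 4 Å MS, CH2Cl2, −40 to 0 °C) proceeds through the benzylic cation stabilised by the para oxygen and comes back to the route at 9.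

**Step 12 (the same concern applies to step 18).** Enolisation of the α-sulfonyloxy ketone or of the α-aryloxy ketone by the base would erode the configuration at C8. The fallback moves the stereo-defining substitution to the ester level, where C8–H is far less acidic. It sets out from phenol 12:
- Mitsunobu reaction with methyl (R)-lactate 13 (PPh3, DIAD, THF, 0 °C to rt, inversion) should give methyl (S)-2-(2-methoxy-4-{(2S,3S,4S,5R)-5-[3-methoxy-4-(triisopropylsilyloxy)phenyl]-3,4-dimethyltetrahydrofuran-2-yl}phenoxy)propanoate F4.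
- Amide formation (MeNH(OMe)·HCl, iPrMgCl, THF, −20 °C) gives (S)-N-methoxy-N-methyl-2-(2-methoxy-4-{(2S,3S,4S,5R)-5-[3-methoxy-4-(triisopropylsilyloxy)phenyl]-3,4-dimethyltetrahydrofuran-2-yl}phenoxy)propanamide F5.
- Addition of 3,4-dimethoxyphenylmagnesium bromide (THF, −20 to 0 °C) comes back to the route at ketone 17.

**Step 19.** Hydride delivery without chelation may show poor facial selectivity, so that the erythro (7S,8R) arm forms alongside the threo arm. The fallback sets C7 by forming the C7–aryl bond and not the C7–H bond. It sets out from phenol 19: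
- Alkylation with commercial ethyl (S)-2-(tosyloxy)propanoate (K2CO3, DMF, 50 °C, inversion) should give ethyl (R)-2-{4-[(2R,3S,4S,5S)-5-(4-{[(1R,2S)-1-(3,4-dimethoxyphenyl)-1-hydroxypropan-2-yl]oxy}-3-methoxyphenyl)-3,4-dimethyltetrahydrofuran-2-yl]-2-methoxyphenoxy}propanoate F6.
- Partial reduction (iBu2AlH, CH2Cl2, −78 °C) gives (R)-2-{4-[(2R,3S,4S,5S)-5-(4-{[(1R,2S)-1-(3,4-dimethoxyphenyl)-1-hydroxypropan-2-yl]oxy}-3-methoxyphenyl)-3,4-dimethyltetrahydrofuran-2-yl]-2-methoxyphenoxy}propanal F7, used at once.
- Chelation-controlled addition of 3,4-dimethoxyphenylmagnesium bromide (MgBr2·OEt2, CH2Cl2, −78 °C) is the complement of the chelated ketone reduction and should give the threo (7R,8R) arm, coming back to the route at 25.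

## Further compounds

F1 | step 7 | 2-{[(1S,2S,3E)-1-(4-benzyloxy-3-methoxyphenyl)-2-methyl-4-(phenylsulfonyl)but-3-en-1-yl]oxy}-2-[3-methoxy-4-(triisopropylsilyloxy)phenyl]acetic acid | COc1cc(ccc1OCc1ccccc1)[C@@H](OC(C(=O)O)c1ccc(O[Si](C(C)C)(C(C)C)C(C)C)c(OC)c1)[C@@H](C)/C=C/S(=O)(=O)c1ccccc1
F2 | step 7 | (2S,3S,4S,5R)-2-(4-benzyloxy-3-methoxyphenyl)-5-[3-methoxy-4-(triisopropylsilyloxy)phenyl]-3-methyl-4-[(phenylsulfonyl)methyl]tetrahydrofuran | COc1cc(ccc1OCc1ccccc1)[C@H]1O[C@@H](c2ccc(O[Si](C(C)C)(C(C)C)C(C)C)c(OC)c2)[C@@H](CS(=O)(=O)c2ccccc2)[C@@H]1C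
F3 | step 5 | methyl 2-bromo-2-[3-methoxy-4-(triisopropylsilyloxy)phenyl]acetate (racemic) | COC(=O)C(Br)c1ccc(O[Si](C(C)C)(C(C)C)C(C)C)c(OC)c1
F4 | step 12 | methyl (S)-2-(2-methoxy-4-{(2S,3S,4S,5R)-5-[3-methoxy-4-(triisopropylsilyloxy)phenyl]-3,4-dimethyltetrahydrofuran-2-yl}phenoxy)propanoate | COC(=O)[C@H](C)Oc1ccc([C@H]2O[C@@H](c3ccc(O[Si](C(C)C)(C(C)C)C(C)C)c(OC)c3)[C@@H](C)[C@@H]2C)cc1OC
F5 | step 12 | (S)-N-methoxy-N-methyl-2-(2-methoxy-4-{(2S,3S,4S,5R)-5-[3-methoxy-4-(triisopropylsilyloxy)phenyl]-3,4-dimethyltetrahydrofuran-2-yl}phenoxy)propanamide | CON(C)C(=O)[C@H](C)Oc1ccc([C@H]2O[C@@H](c3ccc(O[Si](C(C)C)(C(C)C)C(C)C)c(OC)c3)[C@@H](C)[C@@H]2C)cc1OC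
F6 | step 19 | ethyl (R)-2-{4-[(2R,3S,4S,5S)-5-(4-{[(1R,2S)-1-(3,4-dimethoxyphenyl)-1-hydroxypropan-2-yl]oxy}-3-methoxyphenyl)-3,4-dimethyltetrahydrofuran-2-yl]-2-methoxyphenoxy}propanoate | COc1ccc([C@@H](O)[C@H](C)Oc2ccc([C@H]3O[C@@H](c4ccc(O[C@H](C)C(=O)OCC)c(OC)c4)[C@@H](C)[C@@H]3C)cc2OC)cc1OC
F7 | step 19 | (R)-2-{4-[(2R,3S,4S,5S)-5-(4-{[(1R,2S)-1-(3,4-dimethoxyphenyl)-1-hydroxypropan-2-yl]oxy}-3-methoxyphenyl)-3,4-dimethyltetrahydrofuran-2-yl]-2-methoxyphenoxy}propanal | COc1ccc([C@@H](O)[C@H](C)Oc2ccc([C@H]3O[C@@H](c4ccc(O[C@H](C)C=O)c(OC)c4)[C@@H](C)[C@@H]3C)cc2OC)cc1OC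
A1 | alternative 1 | (3S,4S,5S)-5-[4-(benzyloxy)-3-methoxyphenyl]-3,4-dimethyldihydrofuran-2(3H)-one | COc1cc(ccc1OCc1ccccc1)[C@H]1OC(=O)[C@@H](C)[C@@H]1C
A2 | alternative 1 | (S)-5-[4-(benzyloxy)-3-methoxyphenyl]furan-2(5H)-one | COc1cc(ccc1OCc1ccccc1)[C@H]1OC(=O)C=C1
A3 | alternative 2 | dimethyl (2R,4S,5R)-5-[4-(benzyloxy)-3-methoxyphenyl]-4-methyl-2-[3-methoxy-4-(triisopropylsilyloxy)phenyl]tetrahydrofuran-3,3-dicarboxylate | COc1cc(ccc1O[Si](C(C)C)(C(C)C)C(C)C)[C@H]1O[C@@H](c2ccc(OCc3ccccc3)c(OC)c2)[C@@H](C)C1(C(=O)OC)C(=O)OC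
A4 | alternative 2 | dimethyl (2S,3R)-2-[4-(benzyloxy)-3-methoxyphenyl]-3-methylcyclopropane-1,1-dicarboxylate (trans) | COc1cc(ccc1OCc1ccccc1)[C@@H]1[C@@H](C)C1(C(=O)OC)C(=O)OC
A5 | alternative 2 | 3-methoxy-4-(triisopropylsilyloxy)benzaldehyde | COc1cc(C=O)ccc1O[Si](C(C)C)(C(C)C)C(C)C
A6 | alternative 3 | 4-{(2S,3S,4S,5R)-5-[4-(benzyloxy)-3-methoxyphenyl]-3,4-dimethyltetrahydrofuran-2-yl}-2-methoxyphenol | COc1cc(ccc1O)[C@H]1O[C@@H](c2ccc(OCc3ccccc3)c(OC)c2)[C@@H](C)[C@@H]1C
A7 | alternative 3 | (1R,2S,3R)-1-[4-(benzyloxy)-3-methoxyphenyl]-4-(4-hydroxy-3-methoxyphenyl)-2,3-dimethylbutan-1-ol | O[C@@H](c1ccc(OCc2ccccc2)c(OC)c1)[C@@H](C)[C@H](C)Cc1ccc(O)c(OC)c1
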